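The data were generated by integration for substances that don't exist, noise included.

Slowness now marks Thursday's flask: its first product still falls, but ever more gently, and the decision at 40 min is whether to leave that flask alone or act on it.

| setting | Thursday's | Sunday's | flask |
|---|---|---|---|
| starting material | 19 mM | 19 mM | 19 mM |
| reagent | 38 mM | 19 mM | 38.0 mM |
| temperature | 25 °C | 20 °C | 25 °C |
| remark | the very flask that is asked about, followed so far | run made earlier |  |
| time |  |  | 40 min |

| run | time / min | first product / % | starting material / % |
|---|---|---|---|
| Thursday's | 8.00 | 48.1 | 12.0 |
| Thursday's | 15.0 | 40.4 | 3.7 |
| Thursday's | 25.0 | 33.6 | 2.8 |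
| Thursday's | 30.0 | 32.4 | 0.8 |
| Sunday's | 1.50 | 17.5 | 82.8 |
| Sunday's | 4.00 | 32.9 | 61.3 |
| Sunday's | 8.00 | 42.4 | 46.6 |
| Sunday's | 20.0 | 50.1 | 26.2 |

(each reading ± 1 percentage point)

- additions bring no volume worth counting
- what was read earlier has a scatter of 1 percentage point, one standard deviation
- steps thought possible: starting material + reagent -> first product + released group; reagent + first product -> bis adduct + released group; reagent + bis adduct -> triple product + released group; starting material + released group -> side product

- winter: at 40 min add reagent, 100% of the amount charged, then wait 12 min
- spring: at 40 min take out 90% of the released group then present, then wait 12 min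
- summer: at 40 min raise the temperature by 25 K, then wait 12 min
- midnight: change nothing and wait 12 min more

* first product, in percent of the starting material first charged, at 40 min
* what to do for the largest gain in first product; "none" if nothing gains more than 2 percentage points (winter / spring / summer / midnight / none)
* first product present, in percent of the starting material first charged, after summer
* first product present, in percent of the starting material first charged, after midnight

In Thursday's flask first product lost 7.7 percentage points from 8.00 min to 15.0 min, then 8 points from 15.0 min to 30.0 min, a similar loss in twice the time. Placing each mean rate at the middle of its window gives a decay of the loss rate of 0.0658 min⁻¹, the fade constant, a reading with the scatter of its readings. Freezing it assumes that [first product] plus [bis adduct] holds roughly steady while [reagent] decays pseudo-first-order.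

On that assumption, the loss from 30.0 min to 40 min is 2.3 points, so the reckoning made here puts first product near 30.1% at 40 min. Among the steps thought possible, first product is made from starting material, whose last reading of 0.8% is less than the margin of 2 points. The decision here is therefore to leave the flask as it is and take no option.

The forecast differs slightly, with 31% now, 29% after summer and 30% after midnight. It also chooses none, holding that "Waiting or heating just burns the leftover reagent".

    starting material + reagent → first product + released group (k = 11.0 L mol⁻¹ min⁻¹, Ea = 56.0 kJ mol⁻¹)
    reagent + first product → bis adduct + released group (k = 4.70 L mol⁻¹ min⁻¹, Ea = 52.0 kJ mol⁻¹)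
    reagent + bis adduct → triple product + released group (k = 5.90 L mol⁻¹ min⁻¹, Ea = 59.0 kJ mol⁻¹)
    starting material + released group → side product (k = 1.20 L mol⁻¹ min⁻¹, Ea = 47.0 kJ mol⁻¹)
    (constants at 25 °C)

The flask gives 28.4% at 40 min, and the best choice is none, as forecast. First product in this flask is then made at 0.0517 of the rate at which it is used up, less than that rate, each step taken net. The fade constant puts the next 12 min at a loss of 1.3 points, or 27.1%; midnight gives 26.7%, and summer gives 25.5%.

The same flask read at 25 min lies 4.1 points above the 40 min value by the fade constant, which gives 32.5%. The computed value there is 33.2%.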